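**Compound numbers used throughout:** 1 dimethyl 3-hydroxy-3-methylglutarate; 2 its (S)-half-ester; 3 Weinreb amide ester; 4 its triethylsilyl ether; 5 the derived acid; 6 N-hydroxyphthalimide; 7 the N-acyloxyphthalimide; 8 allyl phenyl sulfone; 9 its monomethyl homologue; 10 2-methylbut-3-en-2-yl phenyl sulfone; 11 the prenylated Weinreb amide; 12 2,5-dibromohydroquinone; 13 its bis-MOM ether; 14 the aryllithium; 15 the lithium chelate; 16 the protected ketone; 17 the desilylated ketone; 18 the target.

## The problem

The target 18 is an acyclic eight-carbon chain (C1–C8, methyl groups on C3 and C7) joined through its C1 ketone to a 4-bromo-2,5-dihydroxyphenyl ring (C1'–C6'), so no ring has to be made and the task is chain assembly plus one stereocentre. That centre, C3, is an (R)-configured tertiary carbinol carrying a methyl group and two methylene arms, C2 towards the ketone and C4 towards the olefin. Nothing else in the molecule is stereogenic, so no neighbouring centre can relay to it; the configuration has to come from telling two nearly identical arms apart or from an external chiral agent. The C3 hydroxyl is β to the aryl ketone, so acid or base can dehydrate it to the conjugated enone (which the ortho phenol would then close to a chromanone), and base can cleave C2–C3 by retro-aldol. The bromohydroquinone is easily oxidised, the aryl bromide excludes hydrogenolysis and late palladium chemistry, and the C6=C7 olefin does not tolerate strong acid. C4 is neopentyl-like, so forming C4–C5 by displacement is unrealistic. The enabling feature is that C3 with its OH, CH3 and the C2 and C4 methylenes is the carbon pattern of 3-hydroxy-3-methylglutaric acid: one carboxyl becomes C1, the other can be lost as CO2 to leave a radical on C4, and C5–C8 is a prenyl group that a radical can take from an allylic sulfone.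

## Retrosynthesis

**18 back to 16.** Only O–protecting-group bonds are cut: two methoxymethyl acetals on the phenols and a triethylsilyl ether on the C3 hydroxyl, with the desilylated ketone 17 passed through on the way. The phenols must be masked for the organolithium chemistry, and the silyl ether blocks retro-aldol cleavage, β-lactone formation from the active ester and waste of aryllithium. All three groups are of the kind that mild acidic methanolysis removes in one operation. The forward step must cleave them without dehydrating the tertiary β-hydroxy ketone.

**16 back to 11 and 13.** The aryl–carbonyl bond C1–C1' is cut. A Friedel–Crafts or Fries acylation of a bromohydroquinone would need strong Lewis acid next to a tertiary ether and has no secure regiochemistry. Acylating an aryllithium with a Weinreb amide fixes the position by the halogen that is exchanged. The symmetric dibromide 13 gives one monolithio species 14, and the bromine that remains is the one the target needs. Compound 13 comes in one step from commercial 12. The forward reaction must stop at the ketone, which the chelate 15 ensures, and must not enolise 11.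

**11 back to 7 and 10 (key disconnection).** The C4–C5 bond is cut. Cutting C5–C6 or C3–C4 instead would keep a chiral chain fragment that has to be made separately; cutting C4–C5 reduces the chiral part to a glutarate and delivers the prenyl unit in one piece. The olefin position is fixed by where the sulfonyl group sits in 10. The forward step needs a C4 radical, generated from the N-acyloxyphthalimide 7 by loss of CO2, to add at the free CH2 terminus of 10 and expel the sulfonyl group. It must tolerate the Weinreb amide and the silyl ether and leave C3 alone.

**7 back to 1 via 5, 4, 3 and 2, with 6 as the activating partner.** These are functional-group steps that make the two arms of the glutarate different. The prochiral diester 1 is desymmetrised to the half-ester 2. In (S)-2 the free acid is the arm that must become C2/C1, so it is converted at once into the Weinreb amide 3, which is then carried through as a spectator and is already the acyl donor needed later. The methyl ester is the arm that must become C4; after silylation to 4 it is saponified to 5 and activated with 6 to give 7. This assignment uses the half-ester directly and avoids any ester-to-amide exchange after the key step.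

**10 back to 8, and 13 back to 12.** Two C–CH3 bonds α to sulfur are cut, leading to commercial allyl phenyl sulfone 8 through the monomethyl compound 9. Two O–CH2 bonds are cut to return 13 to commercial 12. Both forward reactions are simple alkylations.

## Roads not taken

Alternative 1: The cut is through the arene itself, at C1'–C2' and C5'–C6'. In the forward direction the diene 4-bromo-2-(triisopropylsilyloxy)furan A2 and the terminal ynone (R)-5,9-dimethyl-5-(triethylsilyloxy)dec-8-en-1-yn-3-one A3 would undergo a [4+2] cycloaddition, and opening of the oxygen bridge would aromatise the adduct to the phenol (R)-1-[4-bromo-5-hydroxy-2-(triisopropylsilyloxy)phenyl]-3,7-dimethyl-3-(triethylsilyloxy)oct-6-en-1-one A1.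
- Merits: the bromine and both oxygens are placed unambiguously, the two phenol oxygens arrive differentiated, and no aryl-metal is needed. Both silyl groups of A1 would fall to fluoride, which is a gentler end-game for the β-hydroxy ketone than acid removal of acetals; in this respect the alternative is better.
- Weak points: it spends its main step building a benzene ring that can be bought with all three heteroatoms in place as 12. The ynone A3 already contains the whole chiral chain, so C3 and the C4–C5 problem remain to be solved elsewhere. Silyloxyfurans such as A2 tend to react with ynones by vinylogous conjugate addition instead of cycloaddition, the bromine of A2 lowers diene reactivity, and the β-silyloxy ynone A3 can eliminate.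
- Comparison: the chosen plan answers the end-game concern with a buffered fluoride/Lewis-acid fallback and uses a one-step arene fragment.

Alternative 2: The cut is C3–C4. (4-Methylpent-3-enyl)magnesium bromide A6, in the presence of CuBr·SMe2 A7 (monovalent copper), would add to C6 of (S)-2-tert-butyl-6-methyl-4H-1,3-dioxin-4-one A5 to give the dioxanone (2S,6R)-2-tert-butyl-6-methyl-6-(4-methylpent-3-enyl)-1,3-dioxan-4-one A4.
- Merits: one C–C bond formation creates the fully substituted carbinol carbon and brings the whole homoprenyl chain of A6, so no prenyl regiochemistry arises. The face is controlled by the acetal centre of A5, a substrate-controlled process that is more secure than an enzyme distinguishing OH from CH3. The lactone carbonyl of A4 is ready for conversion to the aryl ketone. On stereochemical security this route is stronger than the chosen one, and its step count is similar or slightly lower.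
- Weak points: A5 must be prepared over several steps from a chiral-pool hydroxy acid, with stoichiometric chirality. Conjugate addition to a β,β-disubstituted position is sluggish and needs the organocopper reagent from A6 and A7 in stoichiometric amount at low temperature. A4 must then be opened to an acyl donor without over-addition.
- Comparison: the chosen plan sets against this a cheap symmetric diester, chirality from a catalytic enzyme step whose outcome can be assayed on 2 before anything valuable is committed, and access to either enantiomer from the same half-ester by exchanging the roles of the arms.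

Alternative 3: The cut is the C3–O bond, made through a C3–B bond. Bis(pinacolato)diboron A10 would add to the enone (E)-1-[4-bromo-2,5-bis(methoxymethoxy)phenyl]-3,7-dimethylocta-2,6-dien-1-one A9 under catalysis by CuCl A11 (monovalent copper) with a chiral ferrocenyl bisphosphine, an alkoxide base and a protic additive, to give the tertiary boronate (S)-1-[4-bromo-2,5-bis(methoxymethoxy)phenyl]-3,7-dimethyl-3-(4,4,5,5-tetramethyl-1,3,2-dioxaborolan-2-yl)oct-6-en-1-one A8. Stereoretentive oxidation of A8 would give the carbinol.
- Merits: this is the shortest route, about six steps against ten. The enone A9 comes from 14 and a ten-carbon dienoyl donor, the asymmetric step is catalytic, and the boronate in A8 protects C3 from retro-aldol and dehydration until it is oxidised. On step economy it is clearly better.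
- Weak points: the catalyst has to distinguish CH3 from a CH2CH2R chain at a β,β-dialkyl enone, and the level of selectivity for an ortho-substituted aryl ketone cannot be assured. The two olefin isomers of A9 would give opposite enantiomers, and the base can equilibrate them through the dienolate. Copper–boryl species formed from A10 and A11 may attack the aryl bromide.
- Comparison: the chosen plan fixes the stereocentre before the sensitive aryl ketone exists, is independent of olefin geometry, and uses no copper–boryl chemistry next to the C–Br bond.

Key step: step 7

**Assumption on the chemistry:** pig liver esterase is taken to cleave 1 to the (S)-half-ester 2, the sense recorded for this diester; the arm assignment in steps 2–5 follows from it.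

## Route

Step 1
Reactants: 1 dimethyl 3-hydroxy-3-methylpentanedioate (dimethyl 3-hydroxy-3-methylglutarate)
Product: 2 (S)-3-hydroxy-5-methoxy-3-methyl-5-oxopentanoic acid
Conditions: pig liver esterase, 0.1 M phosphate buffer pH 7.5 (pH-stat, 1 M NaOH), 25 °C; then HCl to pH 2–3, EtOAc extraction
Reagents that add atoms: water, O
Why: Enzymatic desymmetrisation by enantiotopic-group-selective ester hydrolysis; the esterase cleaves one of the two enantiotopic methyl esters and the resulting carboxylate is not hydrolysed further, which sets C3 as (S) in 2, the only stereocentre of the route.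

Step 2
Reactants: 2 (S)-3-hydroxy-5-methoxy-3-methyl-5-oxopentanoic acid
Product: 3 methyl (S)-3-hydroxy-5-[methoxy(methyl)amino]-3-methyl-5-oxopentanoate
Conditions: MeNHOMe·HCl, EDC·HCl, HOBt, N-methylmorpholine, CH2Cl2, 0 °C → rt
Reagents that add atoms: N,O-dimethylhydroxylamine hydrochloride, CNOC.Cl
Why: Carbodiimide amide coupling to the Weinreb amide; the tertiary hydroxyl is too hindered to be acylated and the methyl ester is untouched, so the two arms are now chemically distinct and C3, which bears no hydrogen, cannot epimerise.

Step 3
Reactants: 3 methyl (S)-3-hydroxy-5-[methoxy(methyl)amino]-3-methyl-5-oxopentanoate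
Product: 4 methyl (S)-5-[methoxy(methyl)amino]-3-methyl-5-oxo-3-(triethylsilyloxy)pentanoate
Conditions: TESOTf, 2,6-lutidine, CH2Cl2, −78 → 0 °C
Reagents that add atoms: triethylsilyl trifluoromethanesulfonate, CC[Si](CC)(CC)OS(=O)(=O)C(F)(F)F
Why: Silyl triflate silylation of a hindered tertiary alcohol with a non-nucleophilic pyridine base; the ether prevents retro-aldol cleavage, lactonisation of the later active ester and consumption of aryllithium.

Step 4
Reactants: 4 methyl (S)-5-[methoxy(methyl)amino]-3-methyl-5-oxo-3-(triethylsilyloxy)pentanoate
Product: 5 (S)-5-[methoxy(methyl)amino]-3-methyl-5-oxo-3-(triethylsilyloxy)pentanoic acid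
Conditions: LiOH·H2O, THF/H2O (3:1), 0 °C → rt; then 1 M HCl to pH 4 at 0 °C
Reagents that add atoms: lithium hydroxide monohydrate, [Li+].[OH-].O
Why: Saponification; hydroxide attacks the methyl ester much faster than the tertiary N-methoxy-N-methylamide, and a tertiary triethylsilyl ether is stable to cold aqueous base and to a brief pH 4 work-up.

Step 5
Reactants: 5 (S)-5-[methoxy(methyl)amino]-3-methyl-5-oxo-3-(triethylsilyloxy)pentanoic acid; 6 N-hydroxyphthalimide
Product: 7 1,3-dioxoisoindolin-2-yl (S)-5-[methoxy(methyl)amino]-3-methyl-5-oxo-3-(triethylsilyloxy)pentanoate
Conditions: DIC, DMAP (cat.), CH2Cl2, 0 °C → rt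
Reagents that add atoms: none
Why: Steglich-type carbodiimide esterification gives the redox-active N-acyloxyphthalimide needed for single-electron reduction; the silyl ether and the amide are inert.

Step 6
Reactants: 8 allyl phenyl sulfone
Product: 10 2-methylbut-3-en-2-yl phenyl sulfone, via but-3-en-2-yl phenyl sulfone 9 (not isolated)
Conditions: n-BuLi (1.05 equiv), THF, −78 °C, then MeI (1.1 equiv); then n-BuLi (1.1 equiv), −78 °C, then MeI (1.3 equiv), −78 → 0 °C
Reagents that add atoms: iodomethane, CI
Why: Two successive α-deprotonation/alkylation cycles of an allylic sulfone; the sulfonyl-stabilised allyl anion is methylated at the α-carbon each time, and low temperature keeps the terminal olefin from moving into conjugation.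

Step 7
Reactants: 7 1,3-dioxoisoindolin-2-yl (S)-5-[methoxy(methyl)amino]-3-methyl-5-oxo-3-(triethylsilyloxy)pentanoate; 10 2-methylbut-3-en-2-yl phenyl sulfone
Product: 11 (R)-N-methoxy-N,3,7-trimethyl-3-(triethylsilyloxy)oct-6-enamide
Conditions: 10 (4 equiv), Ru(bpy)3(PF6)2 (2 mol%), i-Pr2NEt (2.5 equiv), degassed CH2Cl2 (about 0.2 M in 7), blue LEDs, rt
Reagents that add atoms: none
Why: Visible-light excitation of Ru(bpy)3(PF6)2 (divalent ruthenium) and reductive quenching by i-Pr2NEt give [Ru(bpy)3]PF6 (monovalent ruthenium), which transfers one electron to the phthalimide ester of 7; N–O cleavage and loss of CO2 leave a primary radical on C4. This radical adds to the unsubstituted CH2 terminus of 10 (the future C5) and the adduct radical expels the phenylsulfonyl radical, so C4–C5 forms and the olefin appears between C6 and the gem-dimethyl carbon C7; the sulfonyl radical is reduced to sulfinate, which balances the electron count. The closest known reaction type is the photoredox decarboxylative allylation of N-acyloxyphthalimides with allyl sulfones, a radical addition–fragmentation. No ring closes and no stereocentre is created: C3 is never a radical and carries no group that a neighbouring radical could expel, so its arrangement is kept and only the descriptor changes from (S) to (R) because the arm priorities change. The selectivity needed is regiochemical (prenyl, not 1,1-dimethylallyl) and is secured by the tertiary position of the sulfonyl group, which leaves one accessible olefin terminus and makes the product olefin trisubstituted and unreactive towards a second addition. A radical process is indifferent to the crowding next to the fully substituted C3 that would stop a displacement at C4. No dihydropyridine hydrogen donor is added and 10 is used in excess at high concentration, so that hydrogen-atom capture by the primary radical is disfavoured and any sulfonyl-radical-induced isomerisation of 10 is absorbed.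

Step 8
Reactants: 12 2,5-dibromobenzene-1,4-diol (2,5-dibromohydroquinone)
Product: 13 1,4-dibromo-2,5-bis(methoxymethoxy)benzene
Conditions: MOMCl, i-Pr2NEt, CH2Cl2, 0 °C → rt
Reagents that add atoms: chloromethyl methyl ether, COCCl
Why: Williamson-type O-alkylation of both phenols to methoxymethyl acetals, which survive organolithium reagents; the symmetric product can give only one monolithio species.

Step 9
Reactants: 13 1,4-dibromo-2,5-bis(methoxymethoxy)benzene; 11 (R)-N-methoxy-N,3,7-trimethyl-3-(triethylsilyloxy)oct-6-enamide
Product: 16 (R)-1-[4-bromo-2,5-bis(methoxymethoxy)phenyl]-3,7-dimethyl-3-(triethylsilyloxy)oct-6-en-1-one, via aryllithium 14 (not isolated), via lithium hemiaminal chelate 15 (not isolated)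
Conditions: 13 (2.0 equiv), n-BuLi (1.9 equiv), THF, −78 °C, 30 min; then 11, −78 → −40 °C; AcOH quench at −78 °C
Reagents that add atoms: none
Why: Bromine–lithium exchange on one of two equivalent bromides followed by Weinreb ketone synthesis; the aryllithium adds once and the five-membered lithium chelate 15 persists until the quench, so no tertiary alcohol forms, while the second bromine resists exchange once the ring carries lithium and C3 is not involved.

Step 10
Reactants: 16 (R)-1-[4-bromo-2,5-bis(methoxymethoxy)phenyl]-3,7-dimethyl-3-(triethylsilyloxy)oct-6-en-1-one
Product: 18 (R)-1-(4-bromo-2,5-dihydroxyphenyl)-3-hydroxy-3,7-dimethyloct-6-en-1-one, via desilylated bis-MOM ketone 17 (not isolated)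
Conditions: HCl (about 0.5 M) in degassed MeOH, argon, 0 °C → rt, monitored; NaHCO3 quench
Reagents that add atoms: none
Why: Acid-catalysed methanolysis; the triethylsilyl ether is cleaved first and the two aryl methoxymethyl acetals are then transacetalised to dimethoxymethane, with dilute acid at or below room temperature chosen so that the tertiary β-hydroxy ketone is not dehydrated and the C6=C7 olefin is not protonated.

## Compound list

1 | dimethyl 3-hydroxy-3-methylpentanedioate | COC(=O)CC(C)(O)CC(=O)OC | starting material
2 | (S)-3-hydroxy-5-methoxy-3-methyl-5-oxopentanoic acid | COC(=O)C[C@@](C)(O)CC(=O)O | intermediate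
3 | methyl (S)-3-hydroxy-5-[methoxy(methyl)amino]-3-methyl-5-oxopentanoate | COC(=O)C[C@@](C)(O)CC(=O)N(C)OC | intermediate
4 | methyl (S)-5-[methoxy(methyl)amino]-3-methyl-5-oxo-3-(triethylsilyloxy)pentanoate | COC(=O)C[C@@](C)(O[Si](CC)(CC)CC)CC(=O)N(C)OC | intermediate
5 | (S)-5-[methoxy(methyl)amino]-3-methyl-5-oxo-3-(triethylsilyloxy)pentanoic acid | OC(=O)C[C@@](C)(O[Si](CC)(CC)CC)CC(=O)N(C)OC | intermediate
6 | N-hydroxyphthalimide | ON1C(=O)c2ccccc2C1=O | starting material
7 | 1,3-dioxoisoindolin-2-yl (S)-5-[methoxy(methyl)amino]-3-methyl-5-oxo-3-(triethylsilyloxy)pentanoate | O=C(ON1C(=O)c2ccccc2C1=O)C[C@@](C)(O[Si](CC)(CC)CC)CC(=O)N(C)OC | intermediate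
8 | allyl phenyl sulfone | C=CCS(=O)(=O)c1ccccc1 | starting material
9 | but-3-en-2-yl phenyl sulfone (racemic) | C=CC(C)S(=O)(=O)c1ccccc1 | intermediate
10 | 2-methylbut-3-en-2-yl phenyl sulfone | CC(C)(C=C)S(=O)(=O)c1ccccc1 | intermediate
11 | (R)-N-methoxy-N,3,7-trimethyl-3-(triethylsilyloxy)oct-6-enamide | CC(C)=CCC[C@@](C)(O[Si](CC)(CC)CC)CC(=O)N(C)OC | intermediate
12 | 2,5-dibromobenzene-1,4-diol | Oc1cc(Br)c(O)cc1Br | starting material
13 | 1,4-dibromo-2,5-bis(methoxymethoxy)benzene | COCOc1cc(Br)c(OCOC)cc1Br | intermediate
14 | [4-bromo-2,5-bis(methoxymethoxy)phenyl]lithium | [Li]c1cc(OCOC)c(Br)cc1OCOC | intermediate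
15 | lithium (3R)-1-[4-bromo-2,5-bis(methoxymethoxy)phenyl]-1-[methoxy(methyl)amino]-3,7-dimethyl-3-(triethylsilyloxy)oct-6-en-1-olate (both C1 epimers) | CC(C)=CCC[C@@](C)(O[Si](CC)(CC)CC)CC(O[Li])(N(C)OC)c1cc(OCOC)c(Br)cc1OCOC | intermediate
16 | (R)-1-[4-bromo-2,5-bis(methoxymethoxy)phenyl]-3,7-dimethyl-3-(triethylsilyloxy)oct-6-en-1-one | CC(C)=CCC[C@@](C)(O[Si](CC)(CC)CC)CC(=O)c1cc(OCOC)c(Br)cc1OCOC | intermediate
17 | (R)-1-[4-bromo-2,5-bis(methoxymethoxy)phenyl]-3-hydroxy-3,7-dimethyloct-6-en-1-one | CC(C)=CCC[C@@](C)(O)CC(=O)c1cc(OCOC)c(Br)cc1OCOC | intermediate
18 | (R)-1-(4-bromo-2,5-dihydroxyphenyl)-3-hydroxy-3,7-dimethyloct-6-en-1-one | CC(C)=CCC[C@@](C)(O)CC(=O)c1cc(O)c(Br)cc1O | target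

## Step count and risks

Total step count: 10. Longest linear sequence: 8 steps (steps 1, 2, 3, 4, 5, 7, 9, 10; from 1 to 18). Steps 6 and 8 are one-step side branches.

**Step 7 (key step).**
- What may go wrong: slow addition of the primary C4 radical to an unactivated olefin, so that hydrogen-atom capture from the amine-derived species gives premature reduction. The sulfonyl radical can also run a chain 1,3-shift of 10 to the primary prenyl sulfone, which would then transfer the allyl group through its dimethyl-substituted terminus and erode regiochemistry.
- Fallback: it sets out from 5 and returns at 11, keeping the carboxyl carbon as C5 and forming C5–C6 by polar chemistry. Reduction of 5 with BH3·SMe2 in THF at 0 °C should give (R)-5-hydroxy-N-methoxy-N,3-dimethyl-3-(triethylsilyloxy)pentanamide F1. An Appel reaction (I2, PPh3, imidazole) converts it to (S)-5-iodo-N-methoxy-N,3-dimethyl-3-(triethylsilyloxy)pentanamide F2. Zinc dust with LiCl in THF inserts to give [(S)-5-[methoxy(methyl)amino]-3-methyl-5-oxo-3-(triethylsilyloxy)pentyl]zinc iodide F3, an organozinc that leaves the Weinreb amide alone. Negishi coupling of F3 with 1-bromo-2-methylprop-1-ene under Pd(PPh3)4 (zerovalent palladium) gives 11.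

**Step 1.**
- What may go wrong: incomplete discrimination between the two enantiotopic ester groups, because the groups that distinguish them at C3 (OH and CH3) are of similar size; the enantiomeric purity of 2 must be assayed before going on.
- Fallback: it sets out from 1 and returns at 2 by classical resolution. One equivalent of KOH in methanol gives racemic 3-hydroxy-5-methoxy-3-methyl-5-oxopentanoic acid F4. Crystallisation with 1-phenylethylamine (whichever enantiomer deposits the wanted acid) gives 1-phenylethylammonium (S)-3-hydroxy-5-methoxy-3-methyl-5-oxopentanoate F5, and acidification releases 2.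

**Step 9.**
- What may go wrong: deprotonation of 11 at C2 by the aryllithium in competition with addition, followed by β-elimination of the silyloxy group from the amide enolate; addition is slowed by the fully substituted C3 next to C2.
- Fallback: it sets out from 11 and returns at 16 through the more electrophilic aldehyde. Reduction with i-Bu2AlH in THF at −78 °C gives (R)-3,7-dimethyl-3-(triethylsilyloxy)oct-6-enal F6. Addition of 14 at −78 °C gives (3R)-1-[4-bromo-2,5-bis(methoxymethoxy)phenyl]-3,7-dimethyl-3-(triethylsilyloxy)oct-6-en-1-ol F7 as a mixture of C1 epimers, and Dess–Martin periodinane oxidation gives 16.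

**Step 10.**
- What may go wrong: acid-promoted dehydration of the tertiary β-hydroxy ketone followed by ring closure of the freed ortho phenol onto the enone, or acid-induced addition of the C3 hydroxyl across the C6=C7 olefin, before the less labile C5' acetal has gone.
- Fallback: it sets out from 16 and returns at 18 in two separate operations that keep strong Brønsted acid out of the solution; it adds no compound beyond the list and is entered as F0. Buffered HF·pyridine in THF/pyridine removes only the silyl ether to give 17, which is isolated. ZnBr2 with n-PrSH in CH2Cl2 at 0 °C then cleaves both aryl acetals by Lewis-acid activation and thiol capture.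

## Further compounds

F1 | step 7 | (R)-5-hydroxy-N-methoxy-N,3-dimethyl-3-(triethylsilyloxy)pentanamide | OCC[C@@](C)(O[Si](CC)(CC)CC)CC(=O)N(C)OC
F2 | step 7 | (S)-5-iodo-N-methoxy-N,3-dimethyl-3-(triethylsilyloxy)pentanamide | ICC[C@@](C)(O[Si](CC)(CC)CC)CC(=O)N(C)OC
F3 | step 7 | [(S)-5-[methoxy(methyl)amino]-3-methyl-5-oxo-3-(triethylsilyloxy)pentyl]zinc iodide | I[Zn]CC[C@@](C)(O[Si](CC)(CC)CC)CC(=O)N(C)OC
F4 | step 1 | racemic 3-hydroxy-5-methoxy-3-methyl-5-oxopentanoic acid | COC(=O)CC(C)(O)CC(=O)O
F5 | step 1 | 1-phenylethylammonium (S)-3-hydroxy-5-methoxy-3-methyl-5-oxopentanoate (one amine enantiomer, its stereocentre left unspecified in the SMILES) | COC(=O)C[C@@](C)(O)CC(=O)[O-].CC([NH3+])c1ccccc1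
F6 | step 9 | (R)-3,7-dimethyl-3-(triethylsilyloxy)oct-6-enal | CC(C)=CCC[C@@](C)(O[Si](CC)(CC)CC)CC=O
F7 | step 9 | (3R)-1-[4-bromo-2,5-bis(methoxymethoxy)phenyl]-3,7-dimethyl-3-(triethylsilyloxy)oct-6-en-1-ol (both C1 epimers) | CC(C)=CCC[C@@](C)(O[Si](CC)(CC)CC)CC(O)c1cc(OCOC)c(Br)cc1OCOC
F0 | step 10 | none | none
A1 | alternative 1 | (R)-1-[4-bromo-5-hydroxy-2-(triisopropylsilyloxy)phenyl]-3,7-dimethyl-3-(triethylsilyloxy)oct-6-en-1-one | CC(C)=CCC[C@@](C)(O[Si](CC)(CC)CC)CC(=O)c1cc(O)c(Br)cc1O[Si](C(C)C)(C(C)C)C(C)C
A2 | alternative 1 | 4-bromo-2-(triisopropylsilyloxy)furan | Brc1coc(O[Si](C(C)C)(C(C)C)C(C)C)c1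
A3 | alternative 1 | (R)-5,9-dimethyl-5-(triethylsilyloxy)dec-8-en-1-yn-3-one | CC(C)=CCC[C@@](C)(O[Si](CC)(CC)CC)CC(=O)C#C
A4 | alternative 2 | (2S,6R)-2-tert-butyl-6-methyl-6-(4-methylpent-3-enyl)-1,3-dioxan-4-one | CC(C)=CCC[C@]1(C)CC(=O)O[C@@H](C(C)(C)C)O1
A5 | alternative 2 | (S)-2-tert-butyl-6-methyl-4H-1,3-dioxin-4-one | CC1=CC(=O)O[C@@H](C(C)(C)C)O1
A6 | alternative 2 | (4-methylpent-3-enyl)magnesium bromide | CC(C)=CCC[Mg]Br
A7 | alternative 2 | CuBr·SMe2, bromo(dimethyl sulfide)copper | Br[Cu].CSC
A8 | alternative 3 | (S)-1-[4-bromo-2,5-bis(methoxymethoxy)phenyl]-3,7-dimethyl-3-(4,4,5,5-tetramethyl-1,3,2-dioxaborolan-2-yl)oct-6-en-1-one | CC(C)=CCC[C@@](C)(B1OC(C)(C)C(C)(C)O1)CC(=O)c1cc(OCOC)c(Br)cc1OCOC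
A9 | alternative 3 | (E)-1-[4-bromo-2,5-bis(methoxymethoxy)phenyl]-3,7-dimethylocta-2,6-dien-1-one | CC(C)=CCC/C(C)=C/C(=O)c1cc(OCOC)c(Br)cc1OCOC
A10 | alternative 3 | bis(pinacolato)diboron | CC1(C)OB(OC1(C)C)B1OC(C)(C)C(C)(C)O1
A11 | alternative 3 | CuCl, copper monochloride | Cl[Cu]
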